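The earlier runs and the new flask are simulated for an exercise; noise was put on by code.

The constant worth reading first is a stoichiometric one: the substrate turned over per equivalent of partner, taken from the last reading of the amber run, where partner is the shorter charge.

| flask | substrate | partner | precatalyst | temperature | remark | time |
|---|---|---|---|---|---|---|
| amber | 0.10 M | 0.065 M (fed, over 10 s) | 69 µM | 75 °C | run made earlier; the fed solution adds 0.50 times the starting volume |  |
| ochre | 0.10 M | 0.14 M (fed, over 10 s) | 69 µM | 86 °C | run made earlier; the fed solution adds 0.50 times the starting volume |  |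
| violet | 0.10 M | 0.35 M (fed, over 10 s) | 69 µM | 75 °C | run made earlier; the fed solution adds 0.50 times the starting volume |  |
| eta | 0.10 M | 0.300 M | 69 µM | 80 °C | everything together at the start, the whole solution of partner included, so that from the start the volume is larger by 0.50 times the starting volume | 2.0 min |
| alpha | 0.10 M | 0.0800 M (fed, over 10 s) | 69 µM | 80 °C | the fed solution adds 0.50 times the starting volume | 2.0 min |

| run | time / s | product / % | substrate / % |
|---|---|---|---|
| amber | 10.0 | 18.3 | 81.9 |
| amber | 20.0 | 40.5 | 58.9 |
| amber | 40.0 | 61.7 | 39.6 |
| amber | 60.0 | 63.9 | 37.1 |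
| amber | 80.0 | 65.1 | 36.0 |
| ochre | 10.0 | 43.4 | 57.6 |
| ochre | 12.0 | 54.3 | 46.9 |
| ochre | 25.0 | 98.1 | 0.5 |
| ochre | 40.0 | 99.5 | 0 |
| ochre | 80.0 | 100.4 | 0.6 |
| violet | 10.0 | 39.5 | 58.5 |
| violet | 20.0 | 84.0 | 13.7 |
| violet | 40.0 | 98.8 | 0.4 |
| violet | 60.0 | 98.5 | 0.6 |
| violet | 80.0 | 99.6 | 0.6 |

(scatter of a reading: 1 percentage point)

- which one finishes higher in amount of product, in percent of the substrate charged ("neither" within 2 percentage points) (eta / alpha / neither)
- amount of product at the end, in percent of the substrate charged, eta
- amount of product at the end, in percent of the substrate charged, alpha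

- charges are per starting volume, the dose included; the dosed solution carries all of it

Amber's product column gives 1.00 per equivalent. Its substrate column, a separate reading, gives 0.985. Product and substrate lost part by 1.1 percentage points, about one scatter, so neither column cheats and, as read, the partner counts one to one.

The partner ceiling, the equivalents of partner to substrate read as the fraction of substrate that the partner charge can turn over, is 0.800 for alpha, where partner is the limiting reagent. Through the product constant alpha reaches 80.0%, and through the substrate constant 78.8%. Eta carries 3.00 equivalents, so its ceiling passes one and the substrate charge caps it at 100%; violet, with 3.50 equivalents, read 99.6% at its last point.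

Speed should not interfere in alpha. Amber, cooler than alpha, gained 1.2 points between 60.0 s and 80.0 s, and alpha has twice the first of those times. Violet, cooler than eta, read 98.8% at 40.0 s, though violet's partner was fed and eta's is in from the start. The reckoning here commits to 80.0% for alpha and the whole charge for eta, a gap of 20 points against a margin of 2 points.

The forecast names eta, with eta at 99.5% (93% to 101%) and alpha at 79.5% (76.5% to 81.5%), on the ground that “the reaction is 1:1 and partner-limited”. On alpha it stands 0.5 points below this reckoning.

The flask gives eta 100% and alpha 80.0%, with eta higher.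

precatalyst → free catalyst (k = 1.90 s⁻¹, Ea = 93.0 kJ mol⁻¹); partner + catalyst intermediate A → catalyst intermediate B (k = 3300 M⁻¹ s⁻¹, Ea = 15.0 kJ mol⁻¹); catalyst intermediate C → free catalyst + product (k = 190 s⁻¹, Ea = 56.0 kJ mol⁻¹); partner ⇌ dormant form (K = 0.310, k = 0.190 s⁻¹, Ea = 85.0 kJ mol⁻¹, ΔH = −21.0 kJ mol⁻¹); catalyst intermediate B → by-product + catalyst intermediate C (k = 360 s⁻¹, Ea = 72.0 kJ mol⁻¹); substrate + free catalyst → catalyst intermediate A (k = 21000 M⁻¹ s⁻¹, Ea = 19.0 kJ mol⁻¹); (constants at 80 °C) Alpha stands on its ceiling of 0.800, with 0% of its partner left at 2.00 min. The neighbour is eta's flask with partner cut to 0.750 equiv, everything still in together at the start. Its ceiling is 0.750, under one, and it gives 75.0% of product, with 0% of its partner and 25% of its substrate still there, unbound.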